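**Plan**
- Retrosynthesis: cut the C6–prenyl bond of the dearomatised ring, then the aryl–acyl bond, then the carbinol C–CH3 bond, and finally the two exocyclic bonds of the cyclopentane (CH–isopropenyl and CH–CH2Ar) in one operation.
- Enabling feature: in the cyclopentane, the C(OH)CH3 carbon, the adjacent CH carrying the CH2 link and the next CH carrying isopropenyl (trans to the link) are the C=O, α- and β-carbons of cyclopent-2-en-1-one.
- Forward: methylphloroglucinol is formylated, MOM-protected, reduced and brominated; enone, isopropenyl Grignard reagent and benzylic bromide are then joined in one flask. No ring is closed: the five-membered ring comes from cyclopentenone, the six-membered ring from the arene.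
- Completion: methyl addition, ortho-lithiation/acylation (aldehyde addition, then oxidation), MOM removal and dearomative prenylation at the methyl-bearing ring carbon.
- Stereochemistry: the isopropenyl CH from the chiral copper catalyst; the neighbouring CH from anti alkylation (also the thermodynamic trans ketone); the carbinol from addition opposite the arylmethyl arm; quaternary C6 from a chiral palladium catalyst.

Key step: step 5

Assumption: the target is handled as the enol tautomer drawn (C6 = S in that form); the other β-triketone tautomers are the same compound.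

**Route**

Step 1
Reactants: 1 2,4,6-trihydroxytoluene
Product: 3 2,4,6-trihydroxy-3-methylbenzaldehyde, via aryl iminium chloride 2 (not isolated)
Conditions: POCl3 (1.05 equiv), DMF, EtOAc, 0 °C → rt; then H2O, 60 °C
Reagents that add atoms: N,N-dimethylformamide CN(C)C=O; water O
Why: Vilsmeier–Haack formylation, in which the chloroiminium ion attacks one of the two equivalent free positions of the electron-rich ring and iminium salt 2 is hydrolysed on work-up, one equivalent of reagent limiting diformylation.

Step 2
Reactants: 3 2,4,6-trihydroxy-3-methylbenzaldehyde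
Product: 4 2,4,6-tris(methoxymethoxy)-3-methylbenzaldehyde
Conditions: NaH (3.6 equiv), MOMCl (4 equiv), DMF, 0 °C → rt
Reagents that add atoms: chloromethyl methyl ether COCCl
Why: O-alkylation of the sodium phenoxides by the hard electrophile MOMCl (Williamson-type acetal formation), the strong base also reaching the two hydrogen-bonded ortho hydroxyls.

Step 3
Reactants: 4 2,4,6-tris(methoxymethoxy)-3-methylbenzaldehyde
Product: 5 [2,4,6-tris(methoxymethoxy)-3-methylphenyl]methanol
Conditions: NaBH4, MeOH/THF, 0 °C
Reagents that add atoms: none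
Why: Borohydride reduction of the aldehyde under basic conditions that leave the MOM acetals untouched.

Step 4
Reactants: 5 [2,4,6-tris(methoxymethoxy)-3-methylphenyl]methanol
Product: 6 3-methyl-2,4,6-tris(methoxymethoxy)benzyl bromide
Conditions: PPh3, CBr4, CH2Cl2, −20 → 0 °C; short basic-alumina plug, used at once
Reagents that add atoms: carbon tetrabromide BrC(Br)(Br)Br
Why: Appel bromination proceeds without free acid, so the MOM acetals survive, and the easily ionised bromide is taken straight into the coupling to avoid self-alkylation.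

Step 5
Reactants: 7 cyclopent-2-en-1-one; 8 isopropenylmagnesium bromide; 6 3-methyl-2,4,6-tris(methoxymethoxy)benzyl bromide
Product: 10 (2R,3S)-2-{[2,4,6-tris(methoxymethoxy)-3-methylphenyl]methyl}-3-(prop-1-en-2-yl)cyclopentan-1-one, via bromomagnesium enolate 9 (not isolated)
Conditions: CuBr·SMe2 (5 mol%), Josiphos-type ferrocenyl diphosphine (6 mol%, antipode selected for 3S), 7 (1.05 equiv), slow addition of 8 (1.0 equiv), t-BuOMe, −78 °C; then 6 (0.8 equiv), DMPU, −78 → −20 °C
Reagents that add atoms: none
Why: The chiral Cu(I)–diphosphine complex binds the enone and transfers the isopropenyl group to the β-carbon, leaving the regiodefined bromomagnesium enolate 9, which is then alkylated at C2 by the benzylic bromide. The closest known reaction type is the copper-catalysed asymmetric conjugate addition of Grignard reagents to cyclic enones with trapping of the magnesium enolate by benzylic or allylic halides. No ring is closed; two C–C bonds are formed on the intact five-membered ring. C3 (S) is set by the ligand, and the antipode giving this sense is to be fixed by protonating a sample of 9 and assigning the resulting 3-isopropenylcyclopentanone. C2 (R) is set by approach of the electrophile anti to the C3 substituent, and the 2,3-trans ketone is also the thermodynamic epimer. The step needs 1,4- over 1,2-addition (copper catalysis, slow addition at −78 °C), no cross-coupling of bromide with Grignard reagent (enone in slight excess) and C-monoalkylation without enolate equilibration (reactive bromide as limiting reagent, DMPU, low temperature).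

Step 6
Reactants: 10 (2R,3S)-2-{[2,4,6-tris(methoxymethoxy)-3-methylphenyl]methyl}-3-(prop-1-en-2-yl)cyclopentan-1-one
Product: 11 (1S,2R,3S)-1-methyl-2-{[2,4,6-tris(methoxymethoxy)-3-methylphenyl]methyl}-3-(prop-1-en-2-yl)cyclopentan-1-ol
Conditions: MeLi, anhydrous CeCl3, THF, −78 °C
Reagents that add atoms: methyllithium C[Li] (delivered as methylcerium dichloride)
Why: Organocerium 1,2-addition, in which the weakly basic MeCeCl2 adds to the enolisable ketone without deprotonation and approaches opposite the adjacent C2 arylmethyl group (the C3 isopropenyl group on that face is one carbon further away), setting C1 as S with the hydroxyl cis to the arm.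

Step 7
Reactants: 11 (1S,2R,3S)-1-methyl-2-{[2,4,6-tris(methoxymethoxy)-3-methylphenyl]methyl}-3-(prop-1-en-2-yl)cyclopentan-1-ol; 12 3-methylbutanal
Product: 14 (1S,2R,3S)-2-{[3-(1-hydroxy-3-methylbutyl)-2,4,6-tris(methoxymethoxy)-5-methylphenyl]methyl}-1-methyl-3-(prop-1-en-2-yl)cyclopentan-1-ol (both epimers at the new benzylic carbinol), via dilithiated arene 13 (not isolated)
Conditions: n-BuLi (2.3 equiv), THF, 0 °C; then 12, −78 °C; H2O
Reagents that add atoms: none
Why: Directed ortho-metalation, in which the first equivalent of n-BuLi forms the tertiary alkoxide and the second removes the only aromatic hydrogen, flanked by two coordinating OMOM groups, before the aryllithium adds to the aldehyde; the uncontrolled benzylic carbinol centre is erased in step 8.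

Step 8
Reactants: 14 (1S,2R,3S)-2-{[3-(1-hydroxy-3-methylbutyl)-2,4,6-tris(methoxymethoxy)-5-methylphenyl]methyl}-1-methyl-3-(prop-1-en-2-yl)cyclopentan-1-ol
Product: 15 1-[3-{[(1R,2S,5S)-2-hydroxy-2-methyl-5-(prop-1-en-2-yl)cyclopentyl]methyl}-2,4,6-tris(methoxymethoxy)-5-methylphenyl]-3-methylbutan-1-one
Conditions: Dess–Martin periodinane, pyridine, CH2Cl2, 0 °C → rt
Reagents that add atoms: none
Why: Dess–Martin oxidation turns the secondary benzylic alcohol into the aryl ketone, while the tertiary alcohol cannot be oxidised and pyridine buffers the acetic acid so that acetals and alkene are untouched.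

Step 9
Reactants: 15 1-[3-{[(1R,2S,5S)-2-hydroxy-2-methyl-5-(prop-1-en-2-yl)cyclopentyl]methyl}-2,4,6-tris(methoxymethoxy)-5-methylphenyl]-3-methylbutan-1-one
Product: 16 1-[2,4,6-trihydroxy-3-{[(1R,2S,5S)-2-hydroxy-2-methyl-5-(prop-1-en-2-yl)cyclopentyl]methyl}-5-methylphenyl]-3-methylbutan-1-one
Conditions: HCl (ca. 0.3 M), MeOH/THF, rt
Reagents that add atoms: none
Why: Acid-catalysed transacetalisation to methanol frees the three phenols (the two MOM groups ortho to the acyl group are activated by chelation), and dilute acid at room temperature is chosen so that the tertiary alcohol and the 1,1-disubstituted alkene are not ionised.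

Step 10
Reactants: 16 1-[2,4,6-trihydroxy-3-{[(1R,2S,5S)-2-hydroxy-2-methyl-5-(prop-1-en-2-yl)cyclopentyl]methyl}-5-methylphenyl]-3-methylbutan-1-one; 17 3-methylbut-2-en-1-yl acetate (prenyl acetate)
Product: 18 (6S)-3,5-dihydroxy-4-{[(1R,2S,5S)-2-hydroxy-2-methyl-5-(prop-1-en-2-yl)cyclopentyl]methyl}-6-methyl-2-(3-methylbutanoyl)-6-(3-methylbut-2-en-1-yl)cyclohexa-2,4-dien-1-one (CNP0139230.1)
Conditions: Pd2(dba)3·CHCl3 (2.5 mol%), chiral DACH-phenyl bis(2-diphenylphosphinobenzamide) ligand (7.5 mol%, antipode chosen by screening for 6S), Cs2CO3 (1.0 equiv), degassed THF, 0 °C → rt; acidic work-up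
Reagents that add atoms: none
Why: Proposed new method: Pd(0) ionises prenyl acetate to a π-(1,1-dimethylallyl)palladium complex held in the chiral pocket of the ligand, and the caesium phenoxide of 16 attacks its unsubstituted terminus through the methyl-bearing ring carbon, which is less hindered than the carbon carrying the branched cyclopentylmethyl arm, while any O-prenyl ether re-ionises under Pd(0) and is funnelled to the C-alkylated β-triketone enol; the quaternary centre (6S) is set by the catalyst because the resident stereocentres are too remote, and the closest known reaction types are the Pd-catalysed asymmetric allylic dearomatisation of naphthols and phenols (Tsuji–Trost type) and the non-asymmetric dearomative C-allylation and C-prenylation of acylphloroglucinols.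

**Compound list**

1 | 2,4,6-trihydroxytoluene (2-methylphloroglucinol) | Cc1c(O)cc(O)cc1O | starting material
2 | N-[(2,4,6-trihydroxy-3-methylphenyl)methylidene]-N-methylmethanaminium chloride | Cc1c(O)cc(O)c(C=[N+](C)C)c1O.[Cl-] | intermediate
3 | 2,4,6-trihydroxy-3-methylbenzaldehyde | Cc1c(O)cc(O)c(C=O)c1O | intermediate
4 | 2,4,6-tris(methoxymethoxy)-3-methylbenzaldehyde | COCOc1cc(OCOC)c(C)c(OCOC)c1C=O | intermediate
5 | [2,4,6-tris(methoxymethoxy)-3-methylphenyl]methanol | COCOc1cc(OCOC)c(C)c(OCOC)c1CO | intermediate
6 | 3-methyl-2,4,6-tris(methoxymethoxy)benzyl bromide | COCOc1cc(OCOC)c(C)c(OCOC)c1CBr | intermediate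
7 | cyclopent-2-en-1-one | O=C1C=CCC1 | starting material
8 | isopropenylmagnesium bromide | C=C(C)[Mg]Br | starting material
9 | bromomagnesium (3S)-3-(prop-1-en-2-yl)cyclopent-1-en-1-olate | C=C(C)[C@H]1CCC(O[Mg]Br)=C1 | intermediate
10 | (2R,3S)-2-{[2,4,6-tris(methoxymethoxy)-3-methylphenyl]methyl}-3-(prop-1-en-2-yl)cyclopentan-1-one | C=C(C)[C@H]1CCC(=O)[C@@H]1Cc1c(OCOC)cc(OCOC)c(C)c1OCOC | intermediate
11 | (1S,2R,3S)-1-methyl-2-{[2,4,6-tris(methoxymethoxy)-3-methylphenyl]methyl}-3-(prop-1-en-2-yl)cyclopentan-1-ol | C=C(C)[C@H]1CC[C@](C)(O)[C@@H]1Cc1c(OCOC)cc(OCOC)c(C)c1OCOC | intermediate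
12 | 3-methylbutanal (isovaleraldehyde) | CC(C)CC=O | starting material
13 | lithium (1S,2R,3S)-2-{[3-lithio-2,4,6-tris(methoxymethoxy)-5-methylphenyl]methyl}-1-methyl-3-(prop-1-en-2-yl)cyclopentan-1-olate | C=C(C)[C@H]1CC[C@](C)(O[Li])[C@@H]1Cc1c(OCOC)c([Li])c(OCOC)c(C)c1OCOC | intermediate
14 | (1S,2R,3S)-2-{[3-(1-hydroxy-3-methylbutyl)-2,4,6-tris(methoxymethoxy)-5-methylphenyl]methyl}-1-methyl-3-(prop-1-en-2-yl)cyclopentan-1-ol, epimers at the benzylic carbinol | C=C(C)[C@H]1CC[C@](C)(O)[C@@H]1Cc1c(OCOC)c(C(O)CC(C)C)c(OCOC)c(C)c1OCOC | intermediate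
15 | 1-[3-{[(1R,2S,5S)-2-hydroxy-2-methyl-5-(prop-1-en-2-yl)cyclopentyl]methyl}-2,4,6-tris(methoxymethoxy)-5-methylphenyl]-3-methylbutan-1-one | C=C(C)[C@H]1CC[C@](C)(O)[C@@H]1Cc1c(OCOC)c(C(=O)CC(C)C)c(OCOC)c(C)c1OCOC | intermediate
16 | 1-[2,4,6-trihydroxy-3-{[(1R,2S,5S)-2-hydroxy-2-methyl-5-(prop-1-en-2-yl)cyclopentyl]methyl}-5-methylphenyl]-3-methylbutan-1-one | C=C(C)[C@H]1CC[C@](C)(O)[C@@H]1Cc1c(O)c(C(=O)CC(C)C)c(O)c(C)c1O | intermediate
17 | 3-methylbut-2-en-1-yl acetate (prenyl acetate) | CC(C)=CCOC(C)=O | starting material
18 | (6S)-3,5-dihydroxy-4-{[(1R,2S,5S)-2-hydroxy-2-methyl-5-(prop-1-en-2-yl)cyclopentyl]methyl}-6-methyl-2-(3-methylbutanoyl)-6-(3-methylbut-2-en-1-yl)cyclohexa-2,4-dien-1-one | C=C(C)[C@H]1CC[C@](C)(O)[C@@H]1CC1=C(O)[C@](C)(CC=C(C)C)C(=O)C(C(=O)CC(C)C)=C1O | target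

**Count**

Total steps: 10. Longest linear sequence: 10 steps (1 → 18); compounds 7, 8, 12 and 17 are bought.

**Steps most likely to fail**

1. Step 10 (proposed new method). The risk is alkylation on oxygen or at the ring carbon carrying the cyclopentylmethyl arm, together with weak facial discrimination by the chiral catalyst. The fallback sets out from 16 and uses the classical base-mediated alkylative dearomatisation of acylphloroglucinols: NaOMe in MeOH with prenyl bromide (1-bromo-3-methylbut-2-ene) at 0 °C. This should give C-prenylation at the less hindered methyl-bearing carbon without stereocontrol, so that 18 forms beside its (6R)-epimer F1. The two are diastereomers and would be separated by preparative HPLC, which brings the route back at 18.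

2. Step 5. The risk is that C-benzylation of the bromomagnesium enolate is slow compared with proton exchange with the product (loss of regiochemistry, double alkylation), with copper-mediated coupling of residual Grignard reagent and with self-alkylation of the ionisable bromide. The fallback sets out from 7 and 8 and separates the two bond-forming events. The same copper-catalysed conjugate addition is run with Me3SiCl present, and the enolate is isolated as (S)-trimethyl{[3-(prop-1-en-2-yl)cyclopent-1-en-1-yl]oxy}silane F2, on which the enantiomeric purity can be checked. Methyllithium in THF at 0 °C then releases the regiospecific lithium (3S)-3-(prop-1-en-2-yl)cyclopent-1-en-1-olate F3. This more reactive enolate is alkylated with 6 in THF/DMPU at −78 → −30 °C, again anti to the C3 substituent, returning to the route at 10.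

3. Step 9. The risk is acid-induced ionisation of the tertiary alcohol or protonation of the isopropenyl group during acetal cleavage, followed by capture by the neighbouring phenol (cyclic ether formation) or elimination. The fallback sets out from 15 and avoids Brønsted acid. Me3SiOTf with 2,2′-bipyridyl in MeCN at 0 °C exchanges the three aryl MOM ethers for silyl ethers and silylates the tertiary hydroxyl, giving the tetrakis(trimethylsilyl) compound F4. Desilylation with TBAF buffered by AcOH in THF at 0 °C then returns to the route at 16.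

**Further compounds**

F1 | step 10 | (6R)-3,5-dihydroxy-4-{[(1R,2S,5S)-2-hydroxy-2-methyl-5-(prop-1-en-2-yl)cyclopentyl]methyl}-6-methyl-2-(3-methylbutanoyl)-6-(3-methylbut-2-en-1-yl)cyclohexa-2,4-dien-1-one | C=C(C)[C@H]1CC[C@](C)(O)[C@@H]1CC1=C(O)[C@@](C)(CC=C(C)C)C(=O)C(C(=O)CC(C)C)=C1O
F2 | step 5 | (S)-trimethyl{[3-(prop-1-en-2-yl)cyclopent-1-en-1-yl]oxy}silane | C=C(C)[C@H]1CCC(O[Si](C)(C)C)=C1
F3 | step 5 | lithium (3S)-3-(prop-1-en-2-yl)cyclopent-1-en-1-olate | C=C(C)[C@H]1CCC(O[Li])=C1
F4 | step 9 | 1-[3-{[(1R,2S,5S)-2-methyl-5-(prop-1-en-2-yl)-2-(trimethylsilyloxy)cyclopentyl]methyl}-5-methyl-2,4,6-tris(trimethylsilyloxy)phenyl]-3-methylbutan-1-one | C=C(C)[C@H]1CC[C@](C)(O[Si](C)(C)C)[C@@H]1Cc1c(O[Si](C)(C)C)c(C(=O)CC(C)C)c(O[Si](C)(C)C)c(C)c1O[Si](C)(C)C
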